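**Plan**
1. Retrosynthesis first removes the 5-O-methyl group, the 4′-O-MOM group and the C3–O bond, which leaves the 8-prenylflavone 17.
2. In ring C of 17 the C4 carbonyl lies between C4a of ring A and the C3=C2–aryl unit, and O1 is carried by C8a next to C4a. This is a masked o-hydroxyaryl ynone, so C4a–C4, C4–C3 and O1–C2 are cut to iodophenol 9, carbon monoxide 14 and arylacetylene 13.
3. 9 is cut at the ring–prenyl bond and at C–I back to 3,5-dimethoxyphenol (two MOM-directed ortho-metalations); 13 is cut at the C≡C bond back to 4-hydroxybenzaldehyde.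
4. Forward: rings A and B are bought, ring A is prenylated and iodinated, ring C is the only ring built (step 7), then C3 is hydroxylated and the 4′- and 5-oxygens are unmasked.
5. Stereochemistry: none has to be set, because the target has no stereocentre and no stereogenic double bond.

Key step: step 7

Remark: the molecule is achiral, so "single enantiomer" is read as the one constitution given by the SMILES, and no step needs stereocontrol.

**Step 1**
Reactants: 1 3,5-dimethoxyphenol
Product: 2 1,3-dimethoxy-5-(methoxymethoxy)benzene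
Conditions: MOMCl, iPr2NEt, CH2Cl2, 0 °C → rt
Reagents that add atoms: chloromethyl methyl ether (MOMCl), COCCl
Why: O-alkylation of the phenol with MOMCl and a hindered amine base (Williamson-type acetal formation) is routine for electron-rich phenols and installs the group that directs both later ortho-metalations.

**Step 2**
Reactants: 2 1,3-dimethoxy-5-(methoxymethoxy)benzene; 3 prenyl bromide (1-bromo-3-methylbut-2-ene)
Product: 6 1,5-dimethoxy-3-(methoxymethoxy)-2-(3-methylbut-2-en-1-yl)benzene, via aryllithium 4 (not isolated), via arylcopper 5 (not isolated)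
Conditions: n-BuLi, THF, 0 °C; CuBr·SMe2 (1.0 equiv), −78 °C; then 3, −78 °C → rt
Reagents that add atoms: none
Why: Directed ortho-metalation should place lithium between OMOM and OMe (the better-coordinating acetal and two equivalent sites favour it over the position between the methoxy groups), and after transmetalation to copper the aryl group is allylated at the primary carbon of prenyl bromide (copper-mediated SN2 allylation).

**Step 3**
Reactants: 6 1,5-dimethoxy-3-(methoxymethoxy)-2-(3-methylbut-2-en-1-yl)benzene
Product: 8 2-iodo-1,5-dimethoxy-3-(methoxymethoxy)-4-(3-methylbut-2-en-1-yl)benzene, via aryllithium 7 (not isolated)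
Conditions: n-BuLi, THF, 0 °C; then I2, THF, −78 °C
Reagents that add atoms: iodine, II
Why: A second directed ortho-metalation removes the one remaining ring proton flanked by OMOM and OMe, ring lithiation by n-BuLi being kinetically preferred over deprotonation of the prenyl CH2, and iodinolysis of the aryllithium fixes iodine on the carbon that becomes C4a.

**Step 4**
Reactants: 8 2-iodo-1,5-dimethoxy-3-(methoxymethoxy)-4-(3-methylbut-2-en-1-yl)benzene
Product: 9 2-iodo-3,5-dimethoxy-6-(3-methylbut-2-en-1-yl)phenol
Conditions: conc. HCl (cat.), MeOH, rt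
Reagents that add atoms: none
Why: Acid-catalysed transacetalisation to methanol (MOM deprotection) cleaves the aryl acetal at room temperature, where protonation of the trisubstituted alkene (the entry to chroman formation) and protodeiodination should be too slow to compete.

**Step 5**
Reactants: 10 4-hydroxybenzaldehyde
Product: 11 4-(methoxymethoxy)benzaldehyde
Conditions: MOMCl, iPr2NEt, CH2Cl2, 0 °C → rt
Reagents that add atoms: chloromethyl methyl ether (MOMCl), COCCl
Why: Standard MOM protection of a phenol (O-alkylation), chosen because the acetal withstands amine, carbon monoxide and LDA and can later be removed without touching the 7-methyl ether.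

**Step 6**
Reactants: 11 4-(methoxymethoxy)benzaldehyde
Product: 13 1-ethynyl-4-(methoxymethoxy)benzene, via diazoalkene 12 (not isolated)
Conditions: dimethyl (1-diazo-2-oxopropyl)phosphonate, K2CO3, MeOH, 0 °C → rt
Reagents that add atoms: dimethyl (1-diazo-2-oxopropyl)phosphonate (Ohira–Bestmann reagent), COP(=O)(OC)C(=[N+]=[N-])C(C)=O
Why: Seyferth–Gilbert homologation in the Ohira–Bestmann variant: methanolysis of the reagent frees the diazomethylphosphonate anion, Horner–Wadsworth–Emmons olefination gives the diazoalkene, and loss of nitrogen with 1,2-hydrogen shift gives the terminal alkyne under conditions too mild to harm the acetal.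

**Step 7**
Reactants: 9 2-iodo-3,5-dimethoxy-6-(3-methylbut-2-en-1-yl)phenol; 14 carbon monoxide; 13 1-ethynyl-4-(methoxymethoxy)benzene
Product: 17 5,7-dimethoxy-2-[4-(methoxymethoxy)phenyl]-8-(3-methylbut-2-en-1-yl)-4H-chromen-4-one, via ynone 15 (not isolated), via enaminone 16 (not isolated)
Conditions: PdCl2(dppf) (5 mol%), CO (20 atm), Et2NH, 120 °C, autoclave, copper-free
Reagents that add atoms: none
Why: Oxidative addition of Pd(0) into the C–I bond of 9, CO insertion to the aroyl–palladium species, amine-assisted transfer of the acetylide of 13 and reductive elimination form C4a–C4 and C4–C3 and give the o-hydroxyaryl ynone 15; diethylamine then adds to the β-carbon of the ynone to give enaminone 16, and the phenol oxygen displaces the amine at C2 to form O1–C2. The closest known reaction type is the palladium-catalysed carbonylative Sonogashira coupling–cyclisation of o-iodophenols with terminal alkynes in a secondary amine, which gives flavones directly. Ring C closes by 6-endo-trig addition–elimination on the enaminone, formally a 6-endo-dig oxa-Michael addition to the ynone. No stereocentre is created. Two selectivities are needed: CO insertion must outrun direct alkynylation, which the electron-rich, doubly ortho-substituted aryl–palladium species, the CO pressure and the absence of copper should secure, and 6-endo closure must beat 5-exo closure to the aurone, which the secondary amine secures because the enaminone is electrophilic only at C2. The iodine fixes the site of acylation on ring A, the prenyl group is meta to it and cannot insert, and the MOM ether is inert to amine and CO.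

**Step 8**
Reactants: 17 5,7-dimethoxy-2-[4-(methoxymethoxy)phenyl]-8-(3-methylbut-2-en-1-yl)-4H-chromen-4-one
Product: 20 3-hydroxy-5,7-dimethoxy-2-[4-(methoxymethoxy)phenyl]-8-(3-methylbut-2-en-1-yl)-4H-chromen-4-one, via 3-lithioflavone 18 (not isolated), via boronate 19 (not isolated)
Conditions: LDA, THF, −78 °C; B(OMe)3, −78 → 0 °C; then AcOH, 30% H2O2, 0 °C → rt
Reagents that add atoms: hydrogen peroxide, OO
Why: LDA deprotonates the flavone kinetically at C3 (a known site of flavone lithiation), the borate trap at −78 °C forestalls ring opening of the 3-lithio species, and peroxide-induced 1,2-migration from boron to oxygen (boronate oxidation) should give the flavonol without epoxidising the prenyl alkene.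

**Step 9**
Reactants: 20 3-hydroxy-5,7-dimethoxy-2-[4-(methoxymethoxy)phenyl]-8-(3-methylbut-2-en-1-yl)-4H-chromen-4-one
Product: 21 3-hydroxy-2-(4-hydroxyphenyl)-5,7-dimethoxy-8-(3-methylbut-2-en-1-yl)-4H-chromen-4-one
Conditions: 2 M HCl, MeOH–THF, 40 °C
Reagents that add atoms: none
Why: Acid-catalysed acetal methanolysis (MOM deprotection) is safe here because the prenyl group is flanked by the 7-methoxy group and ring oxygen O1, so no free ortho-hydroxyl is available for cyclisation to a chroman.

**Step 10**
Reactants: 21 3-hydroxy-2-(4-hydroxyphenyl)-5,7-dimethoxy-8-(3-methylbut-2-en-1-yl)-4H-chromen-4-one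
Product: 22 isoanhydroicaritin, 3,5-dihydroxy-2-(4-hydroxyphenyl)-7-methoxy-8-(3-methylbut-2-en-1-yl)-4H-chromen-4-one
Conditions: MgI2·OEt2 (5 equiv), THF, reflux; then 1 M HCl
Reagents that add atoms: none
Why: Chelation-controlled peri-demethylation: magnesium bridges the C4 carbonyl and the 5-methoxy oxygen and iodide removes the methyl group by SN2, whereas the 7-methyl ether cannot chelate and the aprotic, weakly Lewis-acidic medium leaves the prenyl alkene alone, as is known for 5-methoxy-8-prenyl flavonoids.

**Compound list**
1 | 3,5-dimethoxyphenol | COc1cc(O)cc(OC)c1 | starting material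
2 | 1,3-dimethoxy-5-(methoxymethoxy)benzene | COCOc1cc(OC)cc(OC)c1 | intermediate
3 | prenyl bromide (1-bromo-3-methylbut-2-ene) | CC(C)=CCBr | starting material
4 | [2,4-dimethoxy-6-(methoxymethoxy)phenyl]lithium (in situ) | [Li]c1c(OC)cc(OC)cc1OCOC | intermediate
5 | [2,4-dimethoxy-6-(methoxymethoxy)phenyl]copper (in situ) | [Cu]c1c(OC)cc(OC)cc1OCOC | intermediate
6 | 1,5-dimethoxy-3-(methoxymethoxy)-2-(3-methylbut-2-en-1-yl)benzene | COCOc1cc(OC)cc(OC)c1CC=C(C)C | intermediate
7 | [4,6-dimethoxy-2-(methoxymethoxy)-3-(3-methylbut-2-en-1-yl)phenyl]lithium (in situ) | [Li]c1c(OC)cc(OC)c(CC=C(C)C)c1OCOC | intermediate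
8 | 2-iodo-1,5-dimethoxy-3-(methoxymethoxy)-4-(3-methylbut-2-en-1-yl)benzene | COCOc1c(I)c(OC)cc(OC)c1CC=C(C)C | intermediate
9 | 2-iodo-3,5-dimethoxy-6-(3-methylbut-2-en-1-yl)phenol | COc1cc(OC)c(CC=C(C)C)c(O)c1I | intermediate
10 | 4-hydroxybenzaldehyde | O=Cc1ccc(O)cc1 | starting material
11 | 4-(methoxymethoxy)benzaldehyde | COCOc1ccc(C=O)cc1 | intermediate
12 | 1-(2-diazoethenyl)-4-(methoxymethoxy)benzene (in situ) | COCOc1ccc(C=C=[N+]=[N-])cc1 | intermediate
13 | 1-ethynyl-4-(methoxymethoxy)benzene | COCOc1ccc(C#C)cc1 | intermediate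
14 | carbon monoxide | [C-]#[O+] | starting material
15 | 1-[2-hydroxy-4,6-dimethoxy-3-(3-methylbut-2-en-1-yl)phenyl]-3-[4-(methoxymethoxy)phenyl]prop-2-yn-1-one (in situ) | COCOc1ccc(C#CC(=O)c2c(OC)cc(OC)c(CC=C(C)C)c2O)cc1 | intermediate
16 | 3-(diethylamino)-1-[2-hydroxy-4,6-dimethoxy-3-(3-methylbut-2-en-1-yl)phenyl]-3-[4-(methoxymethoxy)phenyl]prop-2-en-1-one (in situ, alkene geometry not defined) | CCN(CC)C(=CC(=O)c1c(OC)cc(OC)c(CC=C(C)C)c1O)c1ccc(OCOC)cc1 | intermediate
17 | 5,7-dimethoxy-2-[4-(methoxymethoxy)phenyl]-8-(3-methylbut-2-en-1-yl)-4H-chromen-4-one | COCOc1ccc(-c2cc(=O)c3c(OC)cc(OC)c(CC=C(C)C)c3o2)cc1 | intermediate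
18 | 3-lithio-5,7-dimethoxy-2-[4-(methoxymethoxy)phenyl]-8-(3-methylbut-2-en-1-yl)-4H-chromen-4-one (in situ) | [Li]c1c(-c2ccc(OCOC)cc2)oc2c(CC=C(C)C)c(OC)cc(OC)c2c1=O | intermediate
19 | dimethyl {5,7-dimethoxy-2-[4-(methoxymethoxy)phenyl]-8-(3-methylbut-2-en-1-yl)-4-oxo-4H-chromen-3-yl}boronate (in situ) | COB(OC)c1c(-c2ccc(OCOC)cc2)oc2c(CC=C(C)C)c(OC)cc(OC)c2c1=O | intermediate
20 | 3-hydroxy-5,7-dimethoxy-2-[4-(methoxymethoxy)phenyl]-8-(3-methylbut-2-en-1-yl)-4H-chromen-4-one | COCOc1ccc(-c2oc3c(CC=C(C)C)c(OC)cc(OC)c3c(=O)c2O)cc1 | intermediate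
21 | 3-hydroxy-2-(4-hydroxyphenyl)-5,7-dimethoxy-8-(3-methylbut-2-en-1-yl)-4H-chromen-4-one | COc1cc(OC)c2c(=O)c(O)c(-c3ccc(O)cc3)oc2c1CC=C(C)C | intermediate
22 | isoanhydroicaritin, 3,5-dihydroxy-2-(4-hydroxyphenyl)-7-methoxy-8-(3-methylbut-2-en-1-yl)-4H-chromen-4-one | COc1cc(O)c2c(=O)c(O)c(-c3ccc(O)cc3)oc2c1CC=C(C)C | target

**Totals and risks**
Total step count: 10. Longest linear sequence: 8 steps (steps 1–4 and 7–10; 1 → 2 → 6 → 8 → 9 → 17 → 20 → 21 → 22). The alkyne branch is 2 steps (steps 5 and 6).

Step 7 (most at risk). Oxidative addition into the hindered, electron-rich C–I bond may be slow, and capture of the aroyl–palladium species by diethylamine (amide formation) or closure in the 5-exo sense may compete.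
Fallback, setting out from 9 and 13 and returning at 17: the ynone is assembled by polar chemistry, the C4 carbon then coming from DMF instead of CO. Alkyne 13 is deprotonated with n-BuLi (THF, −78 °C) to the lithium acetylide F1 and formylated with DMF to 3-[4-(methoxymethoxy)phenyl]prop-2-ynal F2. Iodophenol 9 is converted with n-BuLi (2.2 equiv, THF, −78 °C), by O-deprotonation and iodine–lithium exchange, into the dilithio species F3, which should add to F2 to give the racemic propargylic alcohol F4. MnO2 (CH2Cl2, rt) should oxidise F4 to ynone 15, now isolated, and Et2NH in EtOH (rt → 60 °C) takes it through enaminone 16 to flavone 17.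

Step 3. Deprotonation at the benzylic and allylic CH2 of the prenyl group (lateral lithiation), or at the ring position between the two methoxy groups, may compete with the wanted ring lithiation.
Fallback, setting out from 2 and returning at 9 (6 and 8 are bypassed): iodine is introduced before the prenyl group, so no prenyl C–H is present during lithiation. Aryllithium 4, made from 2 as in step 2, is quenched with I2 to give 2-iodo-1,5-dimethoxy-3-(methoxymethoxy)benzene F5. HCl in MeOH frees 2-iodo-3,5-dimethoxyphenol F6. Its sodium phenoxide (NaH, toluene, rt) is then C-alkylated with 3 at the only free ortho position (ortho-selective C-allylation of a phenoxide in a non-polar solvent) to give 9.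

Step 2. The first lithiation may not discriminate fully between the OMOM/OMe-flanked site and the site between the methoxy groups, and the copper-mediated alkylation may suffer allylic transposition (SN2′).
Fallback, setting out from 1 and returning at 6: the prenyl group is delivered by a sigmatropic shift, for which the two ortho positions of 1 are equivalent. 1 is O-alkylated with 3-chloro-3-methylbut-1-yne (CuCl2 cat., DBU, MeCN, 0 °C) to the 1,1-dimethylpropargyl ether F7. Lindlar semihydrogenation (H2, Pd/CaCO3–Pb, quinoline, EtOAc) gives the 1,1-dimethylallyl ether F8. Aromatic Claisen rearrangement (PhNEt2, 130 °C) gives 3,5-dimethoxy-2-(3-methylbut-2-en-1-yl)phenol F9, and MOMCl/iPr2NEt as in step 1 gives 6.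

**Further compounds**
F1 | step 7 | lithium [4-(methoxymethoxy)phenyl]acetylide | [Li]C#Cc1ccc(OCOC)cc1
F2 | step 7 | 3-[4-(methoxymethoxy)phenyl]prop-2-ynal | COCOc1ccc(C#CC=O)cc1
F3 | step 7 | lithium 2-lithio-3,5-dimethoxy-6-(3-methylbut-2-en-1-yl)phenolate | [Li]c1c(OC)cc(OC)c(CC=C(C)C)c1O[Li]
F4 | step 7 | racemic 1-[2-hydroxy-4,6-dimethoxy-3-(3-methylbut-2-en-1-yl)phenyl]-3-[4-(methoxymethoxy)phenyl]prop-2-yn-1-ol | COCOc1ccc(C#CC(O)c2c(OC)cc(OC)c(CC=C(C)C)c2O)cc1
F5 | step 3 | 2-iodo-1,5-dimethoxy-3-(methoxymethoxy)benzene | COCOc1cc(OC)cc(OC)c1I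
F6 | step 3 | 2-iodo-3,5-dimethoxyphenol | COc1cc(O)c(I)c(OC)c1
F7 | step 2 | 1,3-dimethoxy-5-[(2-methylbut-3-yn-2-yl)oxy]benzene | COc1cc(OC)cc(OC(C)(C)C#C)c1
F8 | step 2 | 1,3-dimethoxy-5-[(2-methylbut-3-en-2-yl)oxy]benzene | COc1cc(OC)cc(OC(C)(C)C=C)c1
F9 | step 2 | 3,5-dimethoxy-2-(3-methylbut-2-en-1-yl)phenol | COc1cc(O)c(CC=C(C)C)c(OC)c1
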